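The unit I reckoned this flask in was millimolar of product per second.

solid substrate 31 mM; acid 0.310 mM; time 2.5 min

    starting material + product ⇌ idle adduct, settled at all times (K1 = 80 M⁻¹)
    starting material ⇌ dormant form (K2 = 0.340, k2 = 0.0445 s⁻¹)
    starting material + acid → weak acid + acid + product (k3 = 13.4 M⁻¹ s⁻¹)
    weak acid ⇌ conjugate base + acid, settled at all times (K4 = 5.0 × 10⁻⁹ M)
    solid substrate ⇌ starting material, rate k5*(cs5 - [starting material]) while solid is left; crystals form when [starting material] > cs5 (cs5 = 9.8 mM, k5 = 0.182 s⁻¹)
    starting material → weak acid + product (k6 = 0.00228 s⁻¹)

- acid is the free proton; pH is minus the decimal logarithm of its molar concentration
- percent here means solid substrate units held: one idle adduct counts as two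
- what is said of product includes idle adduct
- solid substrate is a solid; its amount is given per volume of the solution
- at the start none of the solid substrate is in solution
- what has only dissolved of solid substrate counts as not reacted
- what has gone from starting material into another species counts as reacted, even if it can come back
- in an amount of product, one idle adduct counts as one product
- run time (flask): 2.5 min

- part of the solid substrate that has reacted (what has only dissolved counts as not reacted) at 2.5 min
- pH of the solution at 2.5 min

On the fastest rung of the flask stood the two balances, idle adduct and weak acid, held at every moment. Next came the rise of [starting material] towards its level by dissolution, with a half-life of 0.0635 min, and the exchange with dormant form, at 0.0659 min. Both times are far shorter than the half-lives of starting material reacting, 2.8 min with acid and 5.1 min without, so I expected [starting material] to reach its level early, while dissolution went on feeding the reaction as long as solid was left.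

So I expected a plateau of [starting material] under the solubility. The acid returns in its step, which makes that step pseudo-first-order, and the two routes to product add to 0.00643 s⁻¹. Dissolution must also feed the idle adduct, which puts the plateau at 9.30 mM. The plateau rate, this constant times the plateau, is 0.0598 mM s⁻¹.

The real curve starts from zero, and filling starting material and dormant form costs a lag of 0.123 min, so the mean lies 4.92% under the plateau. That gives 8.54 mM of product. Each product ties up a further 0.427 of starting material as adduct, and with dormant form added I reckoned 49.5% reacted. About 6.36 mM of solid remained by this count, so the plateau lasted the run. Weak acid gives off hardly any proton, so I kept the acid at its charge of 0.310 mM in my reckoning, and the pH with it.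

The forecast gave 49.7% and pH 3.508, holding that the “solid lasts the whole run”; its conversion stood 0.20 percentage points above mine.

The simulation gave 49.8% and pH 3.51, so the forecast held.

This flask had not come to rest. At the plateau rate the solid ends at about 3.74 min, and at 2.5 min it still held 20.1%. After 25.0 min the computed flask had solid substrate at 0%, starting material at 1.10% and product at 96.0%, with 98.9% reacted.

For the neighbour flask with 0.19 mM of acid, the same reckoning gave a plateau rate of 0.0455 mM s⁻¹ and so 6.49 mM of product. The simulation of that neighbour flask gave 6.51 mM of weak acid and 40.4% reacted.

The constants used here are invented.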